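Read the substrate, not the products.

all flasks: substrate 0.20 mM

| run | partner | temperature | remark | time |
|---|---|---|---|---|
| elm | 0.16 mM | 25 °C | run made earlier |  |
| maple | 0.49 mM | 40 °C | run made earlier |  |
| north-east | 0.360 mM | 40 °C |  | 3.0 min |
| east | 0.120 mM | 40 °C |  | 3.0 min |

| run | time / min | bis adduct / % | substrate / % |
|---|---|---|---|
| elm | 0.417 | 0.6 | 95.6 |
| elm | 1.33 | 1.0 | 88.0 |
| elm | 2.00 | 3.0 | 83.5 |
| elm | 3.00 | 5.3 | 77.6 |
| elm | 5.00 | 9.2 | 68.5 |
| elm | 6.00 | 10.8 | 65.4 |
| maple | 0.250 | 2.1 | 85.7 |
| maple | 0.417 | 5.3 | 77.8 |
| maple | 0.667 | 10.6 | 67.6 |
| maple | 1.00 | 17.8 | 57.4 |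
| maple | 2.00 | 35.3 | 38.2 |
| maple | 3.00 | 46.2 | 27.5 |

(scatter of a reading: 0.3 percentage points)

- the winner by amount of bis adduct, in percent of the substrate charged; "neither" if no more than 2 percentage points parts them (north-east / east / neither)
- how much bis adduct is there at the end, in percent of the substrate charged: north-east
- how much bis adduct is there at the end, in percent of the substrate charged: east

- steps that have been proposed: partner + bis adduct <-> triple product; substrate + partner -> single product; partner + single product -> bis adduct

I took s, the fraction of substrate left, and worked with −ln s. Partner enters the main step once, so at one temperature −ln s grows at a rate proportional to c(partner), and I called the factor the substrate clock constant, kS. Leaving the triple product aside for now, each single product costs one partner and each bis adduct two, so c(partner) falls by the charged c(substrate) times the fraction of substrate gone plus the fraction of bis adduct. By this count maple at 1.00 min had 0.369 mM of partner, with a logarithmic mean of 0.427 mM over the stretch, and that reading gave kS = 1.30 mM⁻¹ min⁻¹. I left elm aside because it ran at 25 °C.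

With the main step alone and partner held at its charge, I got s = 24.5% in north-east and 62.6% in east.

Then I added the second step. It also takes partner once, so at one temperature bis adduct follows s, and maple's readings serve as a table of stages. Maple's stage at 2.00 min (38.2% substrate, 35.3% bis adduct) leaves north-east 0.166 mM of partner, and kS puts that stage at 2.95 min, about the asked time. In east, partner is the limiting reagent. There maple's stage at 0.417 min leaves 0.0650 mM and falls at 2.15 min, and its stage at 0.667 min leaves 0.0340 mM and falls at 4.41 min. Between them I read 7.29% of bis adduct.

Last came the triple product. Whatever formed in maple is inside its readings, but it costs partner I had not counted, so I expected north-east slightly behind 35.3%, well ahead of east.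

The forecast also named north-east, with 34.5% and 7.5%, on this ground: “Concentrations depend on the integrated partner exposure”.

The flask gives north-east, with 34.5% against 7.56%.

    partner + bis adduct ⇌ triple product (K = 2300 M⁻¹, k = 8.10 M⁻¹ s⁻¹, Ea = 38.0 kJ mol⁻¹, ΔH = −8.00 kJ mol⁻¹)
    substrate + partner → single product (k = 22.0 M⁻¹ s⁻¹, Ea = 36.0 kJ mol⁻¹)
    partner + single product → bis adduct (k = 47.0 M⁻¹ s⁻¹, Ea = 42.0 kJ mol⁻¹)
    (constants at 40 °C)

In east at 3.00 min, single product was still made 1.75 times faster than it was used up, each step taken net, with 19.4% of it beside 7.56% of bis adduct. With 41% of the partner charge left, kS gives the substrate a half-life of 10.8 min by the main step, and the flask's figure is 11 min.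

For east left until 5.0 min, I started from maple's stage at 0.667 min, which kS had put at 4.41 min, and held partner at my reckoned 0.0340 mM. kS then gave s = 65.9%, with bis adduct just past 10.6%. That flask holds 66.0% substrate and 11.7% bis adduct.

(Readings and results come from a simulation with constants of no real substance, noise included.)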